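**Assumption:** 4-(benzyloxy)-3-methoxybenzyl chloride (7), 4-bromo-2,6-dimethoxyphenol (1) and ethyl (S)-3-hydroxybutanoate (3) are purchased.

**Target check.** The target is C21H28O5: an ArCH2–CH(CH3)–CH(CH3)–CH2Ar′ chain with no ring. C2 is S and bears the guaiacyl CH2. C3 is R and bears the syringyl CH2. The relative configuration is meso-type, and the molecule is chiral only because the two aryl groups differ.

## Retrosynthetic overview
1. The target is a bis-benzyl ether (hydrogenolysis). Its syringyl Ar–CH2 bond is made last, by photochemical Ni/silyl-radical cross-electrophile coupling of a primary alkyl bromide with an aryl bromide at a non-stereogenic CH2.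
2. The guaiacyl-side C–C bond at stereocentre C2 is made by a stereo-inverting electrochemical Ni-catalysed opening of a trans β-lactone with a benzyl chloride (proposed new step). The acid carbon then becomes the CH2 for step 1.
3. The trans β-lactone (the only ring, transient) comes from the anti β-hydroxy acid by lactonisation with retention at the carbinol carbon. That acid comes from Fráter–Seebach methylation of ethyl (S)-3-hydroxybutanoate.
4. Both stereocentres derive from the single chiral-pool centre: the alkylation is diastereocontrolled by it, and the lactone opening is a stereospecific inversion.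

## Route

**Step 1**
Reactants: 1 (4-bromo-2,6-dimethoxyphenol)
Product: 2 (2-(benzyloxy)-5-bromo-1,3-dimethoxybenzene)
Conditions: BnBr, K2CO3, DMF, 60 °C
Reagents that add atoms: benzyl bromide, BrCc1ccccc1
Why: Williamson O-benzylation masks the phenol so that it survives the Ni-catalysed coupling. Benzyl is removed together with the second benzyl group in the last step.

**Step 2**
Reactants: 3 (ethyl (S)-3-hydroxybutanoate)
Product: 4 (ethyl (2S,3S)-3-hydroxy-2-methylbutanoate)
Conditions: LDA (2.2 equiv), THF, –78 → 0 °C; then MeI, DMPU, –78 °C → rt; chromatography to remove the minor syn isomer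
Reagents that add atoms: methyl iodide, CI
Why: Fráter–Seebach alkylation of the Li-chelated alkoxide/ester enolate dianion puts the electrophile anti to the C3 methyl. This sets C2 relative to the existing C3 (S) with no chiral reagent, at about 9:1 anti:syn.

**Step 3**
Reactants: 4
Product: 5 ((2S,3S)-3-hydroxy-2-methylbutanoic acid)
Conditions: LiOH·H2O, THF/H2O, rt; then 1 M HCl
Reagents that add atoms: water/hydroxide, O
Why: Ester saponification. No stereocentre is touched, since the α-proton of the carboxylate is not acidic.

**Step 4**
Reactants: 5
Product: 6 ((3S,4S)-3,4-dimethyloxetan-2-one, trans β-lactone)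
Conditions: PhSO2Cl, pyridine, 0 °C
Reagents that add atoms: none
Why: The hydroxy acid is activated as a mixed sulfonic anhydride, and the hydroxyl attacks the carbonyl. The carbinol C–O bond is not broken, so configuration is retained, and the anti acid gives the unstrained trans lactone.

**Step 5**
Reactants: 6 and 7 (4-(benzyloxy)-3-methoxybenzyl chloride)
Product: 8 ((2S,3S)-4-[4-(benzyloxy)-3-methoxyphenyl]-2,3-dimethylbutanoic acid)
Conditions: NiBr2·bpy (10 mol%), nBu4NBF4, DMA, undivided cell, Zn(+) anode / carbon-felt(–) cathode, 5 mA constant current, rt; then 1 M HCl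
Reagents that add atoms: none
Why: Proposed new method: Ni(0)(bpy) adds to the strained secondary alkyl C–O bond of the lactone in an SN2 fashion with inversion, giving a five-membered nickelalactone. The benzyl radical is generated from the benzyl chloride at Ni(I). Capture at Ni(III) and C(sp3)–C(sp3) reductive elimination retain the inverted geometry, so the new stereocentre is (S) and the acid α-centre stays (S). The closest known reactions are Ni-catalysed reductive cross-electrophile ring-opening of oxetanes and aziridines, and Cu-catalysed Grignard opening of β-lactones at the alkyl–O carbon.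

**Step 6**
Reactants: 8
Product: 9 ((2S,3S)-4-[4-(benzyloxy)-3-methoxyphenyl]-2,3-dimethylbutan-1-ol)
Conditions: BH3·SMe2, THF, 0 °C → rt
Reagents that add atoms: none
Why: Borane reduces carboxylic acids chemoselectively and leaves the benzyl ether and aryl methyl ether untouched. No stereocentre is affected.

**Step 7**
Reactants: 9
Product: 10 ((2S,3S)-1-bromo-4-[4-(benzyloxy)-3-methoxyphenyl]-2,3-dimethylbutane)
Conditions: CBr4, PPh3, CH2Cl2, 0 °C → rt
Reagents that add atoms: carbon tetrabromide, BrC(Br)(Br)Br
Why: Appel bromination at a primary carbon. It is an SN2 at CH2 and leaves the adjacent centre untouched.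

**Step 8**
Reactants: 10 (1 equiv) and 2 (2 equiv)
Product: 11 (bis-benzyl ether of the target)
Conditions: NiBr2·glyme (10 mol%), dtbbpy (10 mol%), [Ir{dF(CF3)ppy}2(dtbbpy)]PF6 (1 mol%), (Me3Si)3SiH (1.5 equiv), Na2CO3 (2 equiv), DME, blue LEDs, rt, 16 h
Reagents that add atoms: none
Why: Silyl-radical halogen abstraction gives a primary alkyl radical, which enters a Ni/photoredox cross-electrophile coupling with the aryl bromide. The radical sits on CH2, not on the stereocentres, so both are preserved. The coupling step itself forms no new stereocentre.

**Step 9**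
Reactants: 11
Product: 12 (target, (2S,3R) bis-phenol)
Conditions: H2 (1 atm), 10% Pd/C, EtOAc/EtOH, rt
Reagents that add atoms: none
Why: Hydrogenolysis removes both O-benzyl groups; the aryl ethers and the sp3 stereocentres are unaffected.

## Compound list
1 | 4-bromo-2,6-dimethoxyphenol | COc1cc(Br)cc(OC)c1O | starting material
2 | 2-(benzyloxy)-5-bromo-1,3-dimethoxybenzene | COc1cc(Br)cc(OC)c1OCc1ccccc1 | intermediate
3 | ethyl (S)-3-hydroxybutanoate | CCOC(=O)C[C@H](C)O | starting material
4 | ethyl (2S,3S)-3-hydroxy-2-methylbutanoate | CCOC(=O)[C@@H](C)[C@H](C)O | intermediate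
5 | (2S,3S)-3-hydroxy-2-methylbutanoic acid | OC(=O)[C@@H](C)[C@H](C)O | intermediate
6 | (3S,4S)-3,4-dimethyloxetan-2-one | C[C@@H]1OC(=O)[C@H]1C | intermediate
7 | 4-(benzyloxy)-3-methoxybenzyl chloride | COc1cc(CCl)ccc1OCc1ccccc1 | starting material
8 | (2S,3S)-4-[4-(benzyloxy)-3-methoxyphenyl]-2,3-dimethylbutanoic acid | OC(=O)[C@@H](C)[C@@H](C)Cc1ccc(OCc2ccccc2)c(OC)c1 | intermediate
9 | (2S,3S)-4-[4-(benzyloxy)-3-methoxyphenyl]-2,3-dimethylbutan-1-ol | OC[C@@H](C)[C@@H](C)Cc1ccc(OCc2ccccc2)c(OC)c1 | intermediate
10 | (2S,3S)-1-bromo-4-[4-(benzyloxy)-3-methoxyphenyl]-2,3-dimethylbutane | BrC[C@@H](C)[C@@H](C)Cc1ccc(OCc2ccccc2)c(OC)c1 | intermediate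
11 | bis-O-benzyl target | COc1cc(C[C@H](C)[C@H](C)Cc2cc(OC)c(OCc3ccccc3)c(OC)c2)ccc1OCc1ccccc1 | intermediate
12 | target, 4-[(2S,3R)-3-(4-hydroxy-3,5-dimethoxybenzyl)… i.e. 2,6-dimethoxy-4-[(2R,3S)-4-(4-hydroxy-3-methoxyphenyl)-2,3-dimethylbutyl]phenol | COc1cc(C[C@H](C)[C@H](C)Cc2cc(OC)c(O)c(OC)c2)ccc1O | target

## Totals
- Total steps: 9.
- Longest linear sequence: 8 steps (2 → 9). Step 1 is a parallel branch that feeds step 8.

## Three steps most likely to fail
1. **Step 5 (proposed new electrochemical lactone opening).** Competing β-hydride elimination to 2-methylbut-2-enoic acid, benzyl homocoupling, or loss of stereospecificity through radical ring-opening could all occur. Fallback: the known Cu-catalysed SN2 opening. Convert 7 to the benzylmagnesium chloride and add it to lactone 6 with CuI (10 mol%) in THF at –20 °C. This cleaves the alkyl–O bond with inversion and gives the same acid 8.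
2. **Step 8 (photochemical cross-electrophile coupling).** The electron-rich, hindered aryl bromide and the β-branched primary bromide may give hydrodehalogenation or homocoupling. Fallback: a two-electron Negishi coupling. Convert 10 to the alkylzinc (Zn, LiCl, THF) and couple with 2 using Pd-PEPPSI-IPr.
3. **Step 4 (β-lactonisation).** Elimination to the enoic acid or oligomerisation may compete, and the small lactone is volatile. Fallback: invert C3 of 4 by Mitsunobu with p-nitrobenzoic acid, then hydrolyse to the syn hydroxy acid. Then close the lactone by Mitsunobu (DEAD, PPh3), which proceeds with inversion at the carbinol carbon and gives the same trans lactone 6.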